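**Plan**
- Retrosynthesis: cut the two methylene bridges (ring A–CH2–ring B, ring B–CH2–ring C), then cut in ring C the C5–acyl bond and the C6–O bond together.
- Enabling feature: ring C (C1 bridge carbon, C2 OH, C3 CH3, C4 OCH3, C5 butyryl, C6 OH) is an ortho-hydroxyaryl ketone whose acyl carbon C5 lies next to the C4 methoxy group. A 3-methoxyaryne C5≡C6 gives exactly this pattern when it takes up butanoic acid.
- Forward, ring C: a benzaldehyde is converted into the 2-silylaryl triflate (benzylation, methylation, Dakin oxidation, carbamate-directed silylation, triflation). The aryne insertion then installs butyryl and OH, and debenzylation frees C2–OH.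
- Forward, chain: ring C is joined to butyrylphloroglucinol (ring B) through a Mannich base and its ortho-quinone methide. The same tactic on ring B attaches butyrylfilicinic acid (ring A), itself made by dearomatising gem-dimethylation; no ring is built in the route.
- Stereochemistry: none to set; the target is achiral.

Key step: step 7

Remark: ring A is handled as the enol tautomer drawn for the target, and the ring C numbering above is used for all ring C precursors.

**Route**

Step 1
Reactants: 1 2,4-dihydroxy-3-methylbenzaldehyde; 2 benzyl bromide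
Product: 3 4-(benzyloxy)-2-hydroxy-3-methylbenzaldehyde
Conditions: NaHCO3, KI (cat.), MeCN, 80 °C
Reagents that add atoms: none
Why: Williamson etherification; the 2-OH is locked in a hydrogen bond to the aldehyde, so the weak base ionises and alkylates only the para 4-OH.

Step 2
Reactants: 3 4-(benzyloxy)-2-hydroxy-3-methylbenzaldehyde
Product: 4 4-(benzyloxy)-2-methoxy-3-methylbenzaldehyde
Conditions: MeI, K2CO3, DMF, rt to 50 °C
Reagents that add atoms: iodomethane, CI
Why: Williamson methylation of the one remaining phenol under a stronger base; no other acidic site is present.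

Step 3
Reactants: 4 4-(benzyloxy)-2-methoxy-3-methylbenzaldehyde
Product: 6 4-(benzyloxy)-2-methoxy-3-methylphenol, via aryl formate 5 (not isolated)
Conditions: mCPBA, CH2Cl2, 0 °C to rt; aq. NaHCO3 wash; then K2CO3 (cat.), MeOH, rt
Reagents that add atoms: 3-chloroperoxybenzoic acid, OOC(=O)c1cccc(Cl)c1
Why: Dakin-type Baeyer–Villiger oxidation; the electron-rich aryl group migrates in the Criegee intermediate to give formate 5, which mild methanolysis cleaves to the phenol (oxygen now on C5).

Step 4
Reactants: 6 4-(benzyloxy)-2-methoxy-3-methylphenol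
Product: 7 4-(benzyloxy)-2-methoxy-3-methylphenyl N-(propan-2-yl)carbamate
Conditions: i-PrNCO, Et3N (cat.), CH2Cl2, rt
Reagents that add atoms: 2-isocyanatopropane, CC(C)N=C=O
Why: Base-catalysed addition of the phenol to the isocyanate gives a carbamate that directs ortho-metalation strongly and can later be removed under mild base.

Step 5
Reactants: 7 4-(benzyloxy)-2-methoxy-3-methylphenyl N-(propan-2-yl)carbamate
Product: 10 4-(benzyloxy)-2-methoxy-3-methyl-6-(trimethylsilyl)phenyl N-(propan-2-yl)carbamate, via N-silyl carbamate 8 (not isolated), via bis-silyl carbamate 9 (not isolated)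
Conditions: TMSOTf, TMEDA, Et2O, 0 °C to rt; then n-BuLi, TMEDA, −78 °C; TMSCl, −78 °C to rt; aq. NaHSO4
Reagents that add atoms: chlorotrimethylsilane, C[Si](C)(C)Cl
Why: Directed ortho-metalation (Snieckus–Hoppe type); N-silylation by TMSOTf masks the N–H, deprotonation can then occur only at C6 (the other ortho position, C4, carries OCH3), the metalated carbon is silylated, and work-up hydrolyses the N–Si bond.

Step 6
Reactants: 10 4-(benzyloxy)-2-methoxy-3-methyl-6-(trimethylsilyl)phenyl N-(propan-2-yl)carbamate
Product: 12 4-(benzyloxy)-2-methoxy-3-methyl-6-(trimethylsilyl)phenyl trifluoromethanesulfonate, via silylphenol 11 (not isolated)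
Conditions: Et2NH, DBU, MeCN, 40 °C; then PhNTf2, rt
Reagents that add atoms: N-phenylbis(trifluoromethanesulfonimide), O=S(=O)(N(c1ccccc1)S(=O)(=O)C(F)(F)F)C(F)(F)F
Why: E1cB cleavage of the N-monoalkyl carbamate (isopropyl isocyanate is expelled and trapped by diethylamine as the urea), followed by triflation of phenoxide 11 in the same flask, the standard entry to 2-silylaryl triflates.

Step 7
Reactants: 12 4-(benzyloxy)-2-methoxy-3-methyl-6-(trimethylsilyl)phenyl trifluoromethanesulfonate; 13 butanoic acid
Product: 15 1-[4-(benzyloxy)-6-hydroxy-2-methoxy-3-methylphenyl]butan-1-one, via aryne 14 (not isolated)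
Conditions: CsF (4 equiv), THF, 125 °C, sealed tube; 12 : 13 about 1.2 : 1
Reagents that add atoms: none
Why: Fluoride attacks silicon and triflate leaves, giving aryne 14 (C5≡C6); caesium butanoate adds through oxygen to C6, the aryne carbon remote from the C4 methoxy group, because the inductively withdrawing OCH3 makes C6 the more electrophilic terminus and stabilises the negative charge developing at C5. The C5 aryl anion then attacks the neighbouring ester carbonyl, and the strained four-membered hemiketal alkoxide opens to the C5 ketone and the C6 phenoxide, so the C6–O and C5–C(acyl) bonds form in one operation. The closest known reaction type is the insertion of arynes from 2-silylaryl triflates into the C–O bond of carboxylic acids to give ortho-hydroxyaryl ketones, which proceeds in hot THF where no proton source intercepts the aryl anion. No ring persists in the product and no stereocentre is formed. The selectivity needed is the side of addition to the unsymmetrical aryne together with acyl transfer in preference to protonation; the first is secured by the C4 methoxy group beside the triple bond, the second by the aprotic medium with the acid held as its caesium salt.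

Step 8
Reactants: 15 1-[4-(benzyloxy)-6-hydroxy-2-methoxy-3-methylphenyl]butan-1-one
Product: 16 1-(4,6-dihydroxy-2-methoxy-3-methylphenyl)butan-1-one
Conditions: H2 (1 atm), 10% Pd/C, EtOAc, rt
Reagents that add atoms: none
Why: Hydrogenolysis of the benzyl ether; the hydrogen-bonded aryl ketone and the methyl ether should not be reduced under these neutral conditions.

Step 9
Reactants: 16 1-(4,6-dihydroxy-2-methoxy-3-methylphenyl)butan-1-one
Product: 17 1-{3-[(dimethylamino)methyl]-2,4-dihydroxy-6-methoxy-5-methylphenyl}butan-1-one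
Conditions: Me2N=CH2+ I− (Eschenmoser's salt), MeCN, rt; aq. NaHCO3
Reagents that add atoms: N,N-dimethylmethyleneiminium iodide, C=[N+](C)C.[I-]
Why: Phenolic Mannich reaction; C1 is the only unsubstituted ring carbon and lies between two hydroxyl groups, so the iminium ion has a single site of attack.

Step 10
Reactants: 18 benzene-1,3,5-triol (phloroglucinol); 13 butanoic acid
Product: 19 1-(2,4,6-trihydroxyphenyl)butan-1-one
Conditions: BF3·OEt2 (solvent and promoter), 90 °C; then aq. NaOAc
Reagents that add atoms: none
Why: Friedel–Crafts acylation of phloroglucinol with the free acid; the first acyl group deactivates the ring and is held as a boron chelate until work-up, which limits diacylation.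

Step 11
Reactants: 17 1-{3-[(dimethylamino)methyl]-2,4-dihydroxy-6-methoxy-5-methylphenyl}butan-1-one; 19 1-(2,4,6-trihydroxyphenyl)butan-1-one
Product: 21 1-{3-[(3-butanoyl-2,4,6-trihydroxyphenyl)methyl]-2,4-dihydroxy-6-methoxy-5-methylphenyl}butan-1-one, via quinone methide 20 (not isolated)
Conditions: 19 (3 equiv), 1,4-dioxane, 90 °C, N2 sweep
Reagents that add atoms: none
Why: Thermal loss of dimethylamine from the phenolic Mannich base gives ortho-quinone methide 20, which is C-alkylated by the electron-rich ring of 19 (Michael-type addition); the excess of 19 suppresses double alkylation.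

Step 12
Reactants: 21 1-{3-[(3-butanoyl-2,4,6-trihydroxyphenyl)methyl]-2,4-dihydroxy-6-methoxy-5-methylphenyl}butan-1-one
Product: 22 1-[3-({3-butanoyl-5-[(dimethylamino)methyl]-2,4,6-trihydroxyphenyl}methyl)-2,4-dihydroxy-6-methoxy-5-methylphenyl]butan-1-one
Conditions: Me2N=CH2+ I−, MeCN, 0 °C to rt; aq. NaHCO3
Reagents that add atoms: N,N-dimethylmethyleneiminium iodide, C=[N+](C)C.[I-]
Why: Second phenolic Mannich reaction; the only unsubstituted aromatic carbon left in 21 is on ring B, flanked by two hydroxyl groups.

Step 13
Reactants: 19 1-(2,4,6-trihydroxyphenyl)butan-1-one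
Product: 23 2-butanoyl-3,5-dihydroxy-6,6-dimethylcyclohexa-2,4-dien-1-one (butyrylfilicinic acid)
Conditions: NaOMe, MeI (about 2 equiv), MeOH, 0 °C to rt
Reagents that add atoms: iodomethane, CI
Why: Dearomatising C-methylation of the acylphloroglucinol, the standard entry to acylfilicinic acids; two methyl groups enter at one ring carbon to give the non-aromatic gem-dimethyl β-triketone, which is separated from under- and over-methylated material.

Step 14
Reactants: 22 1-[3-({3-butanoyl-5-[(dimethylamino)methyl]-2,4,6-trihydroxyphenyl}methyl)-2,4-dihydroxy-6-methoxy-5-methylphenyl]butan-1-one; 23 2-butanoyl-3,5-dihydroxy-6,6-dimethylcyclohexa-2,4-dien-1-one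
Product: 25 Filixsaure, 2-butanoyl-4-({3-butanoyl-5-[(3-butanoyl-2,6-dihydroxy-4-methoxy-5-methylphenyl)methyl]-2,4,6-trihydroxyphenyl}methyl)-3,5-dihydroxy-6,6-dimethylcyclohexa-2,4-dien-1-one, via quinone methide 24 (not isolated)
Conditions: 23 (2 equiv), 1,4-dioxane, 80–90 °C, N2 sweep; dilute HCl work-up
Reagents that add atoms: none
Why: Loss of dimethylamine from 22 gives ring B ortho-quinone methide 24, which the enolised β-triketone 23 attacks through its only C–H carbon (Michael addition); neither partner has another carbon that can be alkylated.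

**Compound list**
1 | 2,4-dihydroxy-3-methylbenzaldehyde | Cc1c(O)ccc(C=O)c1O | starting material
2 | benzyl bromide | BrCc1ccccc1 | starting material
3 | 4-(benzyloxy)-2-hydroxy-3-methylbenzaldehyde | Cc1c(OCc2ccccc2)ccc(C=O)c1O | intermediate
4 | 4-(benzyloxy)-2-methoxy-3-methylbenzaldehyde | COc1c(C)c(OCc2ccccc2)ccc1C=O | intermediate
5 | 4-(benzyloxy)-2-methoxy-3-methylphenyl formate | COc1c(C)c(OCc2ccccc2)ccc1OC=O | intermediate (not isolated)
6 | 4-(benzyloxy)-2-methoxy-3-methylphenol | COc1c(C)c(OCc2ccccc2)ccc1O | intermediate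
7 | 4-(benzyloxy)-2-methoxy-3-methylphenyl N-(propan-2-yl)carbamate | CC(C)NC(=O)Oc1ccc(OCc2ccccc2)c(C)c1OC | intermediate
8 | 4-(benzyloxy)-2-methoxy-3-methylphenyl N-(propan-2-yl)-N-(trimethylsilyl)carbamate | CC(C)N([Si](C)(C)C)C(=O)Oc1ccc(OCc2ccccc2)c(C)c1OC | intermediate (not isolated)
9 | 4-(benzyloxy)-2-methoxy-3-methyl-6-(trimethylsilyl)phenyl N-(propan-2-yl)-N-(trimethylsilyl)carbamate | CC(C)N([Si](C)(C)C)C(=O)Oc1c([Si](C)(C)C)cc(OCc2ccccc2)c(C)c1OC | intermediate (not isolated)
10 | 4-(benzyloxy)-2-methoxy-3-methyl-6-(trimethylsilyl)phenyl N-(propan-2-yl)carbamate | CC(C)NC(=O)Oc1c([Si](C)(C)C)cc(OCc2ccccc2)c(C)c1OC | intermediate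
11 | 4-(benzyloxy)-2-methoxy-3-methyl-6-(trimethylsilyl)phenol | COc1c(C)c(OCc2ccccc2)cc([Si](C)(C)C)c1O | intermediate (not isolated)
12 | 4-(benzyloxy)-2-methoxy-3-methyl-6-(trimethylsilyl)phenyl trifluoromethanesulfonate | COc1c(C)c(OCc2ccccc2)cc([Si](C)(C)C)c1OS(=O)(=O)C(F)(F)F | intermediate
13 | butanoic acid | CCCC(=O)O | starting material
14 | 5-(benzyloxy)-3-methoxy-4-methyl-1,2-didehydrobenzene (aryne) | COC1=C(C)C(OCc2ccccc2)=CC#C1 | intermediate (not isolated)
15 | 1-[4-(benzyloxy)-6-hydroxy-2-methoxy-3-methylphenyl]butan-1-one | CCCC(=O)c1c(O)cc(OCc2ccccc2)c(C)c1OC | intermediate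
16 | 1-(4,6-dihydroxy-2-methoxy-3-methylphenyl)butan-1-one | CCCC(=O)c1c(O)cc(O)c(C)c1OC | intermediate
17 | 1-{3-[(dimethylamino)methyl]-2,4-dihydroxy-6-methoxy-5-methylphenyl}butan-1-one | CCCC(=O)c1c(O)c(CN(C)C)c(O)c(C)c1OC | intermediate
18 | benzene-1,3,5-triol | Oc1cc(O)cc(O)c1 | starting material
19 | 1-(2,4,6-trihydroxyphenyl)butan-1-one | CCCC(=O)c1c(O)cc(O)cc1O | intermediate
20 | 4-butanoyl-5-hydroxy-3-methoxy-2-methyl-6-methylidenecyclohexa-2,4-dien-1-one | CCCC(=O)C1=C(O)C(=C)C(=O)C(C)=C1OC | intermediate (not isolated)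
21 | 1-{3-[(3-butanoyl-2,4,6-trihydroxyphenyl)methyl]-2,4-dihydroxy-6-methoxy-5-methylphenyl}butan-1-one | CCCC(=O)c1c(O)c(Cc2c(O)cc(O)c(C(=O)CCC)c2O)c(O)c(C)c1OC | intermediate
22 | 1-[3-({3-butanoyl-5-[(dimethylamino)methyl]-2,4,6-trihydroxyphenyl}methyl)-2,4-dihydroxy-6-methoxy-5-methylphenyl]butan-1-one | CCCC(=O)c1c(O)c(Cc2c(O)c(CN(C)C)c(O)c(C(=O)CCC)c2O)c(O)c(C)c1OC | intermediate
23 | 2-butanoyl-3,5-dihydroxy-6,6-dimethylcyclohexa-2,4-dien-1-one | CCCC(=O)C1=C(O)C=C(O)C(C)(C)C1=O | intermediate
24 | 2-butanoyl-4-[(3-butanoyl-2,6-dihydroxy-4-methoxy-5-methylphenyl)methyl]-3,5-dihydroxy-6-methylidenecyclohexa-2,4-dien-1-one | C=C1C(=O)C(C(=O)CCC)=C(O)C(Cc2c(O)c(C)c(OC)c(C(=O)CCC)c2O)=C1O | intermediate (not isolated)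
25 | Filixsaure, 2-butanoyl-4-({3-butanoyl-5-[(3-butanoyl-2,6-dihydroxy-4-methoxy-5-methylphenyl)methyl]-2,4,6-trihydroxyphenyl}methyl)-3,5-dihydroxy-6,6-dimethylcyclohexa-2,4-dien-1-one | CCCC(=O)C1=C(O)C(Cc2c(O)c(Cc3c(O)c(C)c(OC)c(C(=O)CCC)c3O)c(O)c(C(=O)CCC)c2O)=C(O)C(C)(C)C1=O | target

**Step count**
Total: 14 steps. Longest linear sequence: 12 steps (steps 1–9, 11, 12, 14 from compound 1); steps 10 and 13 are side branches.

**Steps most likely to fail**

Step 7. The C5 aryl anion may be protonated before the acyl group has migrated, leaving only O-arylation (the aryl butanoate), or the product phenoxide may be consumed by further aryne. The fallback sets out from 12 and returns at 15. The same aryne 14 would be generated with CsF in DMF at room temperature, where it inserts into the C=O π bond of the formamide instead of the C–O σ bond of an acid. The amide oxygen again bonds to C6 and the formyl carbon to C5, and the [2+2] adduct should open to 3-(benzyloxy)-6-[(dimethylamino)methylidene]-5-methoxy-4-methylcyclohexa-2,4-dien-1-one F1. Aqueous work-up should hydrolyse this to 4-(benzyloxy)-6-hydroxy-2-methoxy-3-methylbenzaldehyde F2. Addition of excess n-PrMgBr in THF at 0 °C should then give racemic 1-[4-(benzyloxy)-6-hydroxy-2-methoxy-3-methylphenyl]butan-1-ol F3, and MnO2 in CH2Cl2 should oxidise this benzylic alcohol to ketone 15.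

Step 14. During the thermal amine elimination the methylene bridge already present may exchange (retro-Michael fragmentation and recombination of the ring B–ring C unit), or the elimination from the internally hydrogen-bonded Mannich base may be too slow. The fallback sets out from 21 and 23 and returns at 25, reversing the roles of the partners so that step 12 is not needed. Triketone 23 would be treated with Eschenmoser's salt in MeCN at −20 °C to give 2-butanoyl-4-[(dimethylamino)methyl]-3,5-dihydroxy-6,6-dimethylcyclohexa-2,4-dien-1-one F4. Its amine should leave near room temperature to give the more electrophilic 2-butanoyl-3-hydroxy-6,6-dimethyl-4-methylidenecyclohex-2-ene-1,5-dione F5, which is captured by the one free ring B carbon of 21 to give 25.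

Step 5. Deprotonation at the benzylic CH2 of the benzyl ether (followed by Wittig rearrangement) or anionic Fries migration of the carbamate may compete with ortho-metalation at C6. The fallback sets out from 6 and returns at 12, replacing steps 4–6 by a bromine–lithium exchange route. Phenol 6 would be brominated with NBS and catalytic i-Pr2NH in CH2Cl2, ortho to the free hydroxyl (the para position carries the benzyloxy group), to give 4-(benzyloxy)-6-bromo-2-methoxy-3-methylphenol F6. HMDS would convert it into {[4-(benzyloxy)-6-bromo-2-methoxy-3-methylphenyl]oxy}trimethylsilane F7. n-BuLi in THF at −78 °C should then effect bromine–lithium exchange, which is faster than benzylic deprotonation, followed by 1,3 O-to-C silyl shift (retro-Brook) to the lithium salt of 11. This is triflated in the same flask with Tf2O to give 12.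

**Further compounds**
F1 | step 7 | 3-(benzyloxy)-6-[(dimethylamino)methylidene]-5-methoxy-4-methylcyclohexa-2,4-dien-1-one | CN(C)C=C1C(=O)C=C(OCc2ccccc2)C(C)=C1OC
F2 | step 7 | 4-(benzyloxy)-6-hydroxy-2-methoxy-3-methylbenzaldehyde | COc1c(C)c(OCc2ccccc2)cc(O)c1C=O
F3 | step 7 | 1-[4-(benzyloxy)-6-hydroxy-2-methoxy-3-methylphenyl]butan-1-ol (racemic) | CCCC(O)c1c(O)cc(OCc2ccccc2)c(C)c1OC
F4 | step 14 | 2-butanoyl-4-[(dimethylamino)methyl]-3,5-dihydroxy-6,6-dimethylcyclohexa-2,4-dien-1-one | CCCC(=O)C1=C(O)C(CN(C)C)=C(O)C(C)(C)C1=O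
F5 | step 14 | 2-butanoyl-3-hydroxy-6,6-dimethyl-4-methylidenecyclohex-2-ene-1,5-dione | CCCC(=O)C1=C(O)C(=C)C(=O)C(C)(C)C1=O
F6 | step 5 | 4-(benzyloxy)-6-bromo-2-methoxy-3-methylphenol | COc1c(C)c(OCc2ccccc2)cc(Br)c1O
F7 | step 5 | {[4-(benzyloxy)-6-bromo-2-methoxy-3-methylphenyl]oxy}trimethylsilane | COc1c(C)c(OCc2ccccc2)cc(Br)c1O[Si](C)(C)C
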